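All runs are calculated with constants of no real substance.

The summer run gains 26.1% in its first 10.0 min but 2.4 percentage points in its last 10.0 min, and the dusk run bends the same way.

all flasks: substrate 0.020 M

| charge | coupling partner | initiator | temperature | remark | time |
|---|---|---|---|---|---|
| dusk | 2 equiv | 3.4 mol% | −10 °C | run made earlier |  |
| summer | 2 equiv | 7.5 mol% | 10 °C | run made earlier |  |
| noon | 1 equiv | 5 mol% | −10 °C | run made earlier |  |
| maple | 2.00 equiv | 5 mol% |  | at 25 °C until 6.0 min, from then on at −5 °C | 20 min |
| ash | 2.00 equiv | 5 mol% |  | at 25 °C throughout | 20 min |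

| run | time / min | target / % |
|---|---|---|
| dusk | 12.0 | 3.2 |
| dusk | 25.0 | 7.3 |
| dusk | 30.0 | 8.8 |
| dusk | 60.0 | 15.3 |
| dusk | 150 | 24.3 |
| summer | 10.0 | 26.1 |
| summer | 20.0 | 39.4 |
| summer | 30.0 | 47.9 |
| summer | 40.0 | 52.3 |
| summer | 50.0 | 54.7 |
| noon | 12.0 | 2.4 |
| noon | 30.0 | 5.9 |
| noon | 60.0 | 9.8 |
| noon | 80.0 | 12.9 |
| noon | 150 | 18.8 |

(readings scatter by 0.3 percentage points)



- the winner by amount of target, in percent of the substrate charged; "neither" if no more than 2 percentage points parts them (maple / ash / neither)
- how much target is there at the end, in percent of the substrate charged: maple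
- how much target is there at the end, in percent of the substrate charged: ash

There are two views of that bend. The forecast reads it so: “so the active species dies rather than the reagents running out”. It gives maple 41.5%, ash 62% and names ash the winner.

I hold that the target is being eaten. The gain rate is then a making rate minus a pseudo-first-order loss constant κ times the target, and the target approaches a balance level, the making rate over κ.

Gain against mean target, first and last intervals of summer, gives κ = 0.0586 min⁻¹. The first gain rate over κ gives a level of 44.5%, below the last reading. So I go round once more: target was already being lost in that first interval, so I add κ times its mean to the making rate, and the level becomes 57.6%. Dusk, treated the same way, gives κ = 0.0153 min⁻¹ and a level of 26.3%.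

I take the making rate to go with the root of the initiator, as the forecast does, and the loss to be free of it. I also draw the logarithms of level and κ straight against temperature, which is crude out at 25 °C. At 5 mol% this gives 62.9% with κ = 0.160 min⁻¹ at 25 °C. The balance level of maple's cold stretch is 35.2%, with κ = 0.0214 min⁻¹.

Maple reaches 38.9% at the change, above that level, so I have it sink to 37.9%, not climb. Ash comes to 60.3%.

The flasks give maple 37.9% and ash 51.8%, so the winner is ash. Ash falls short of both numbers, ending with substrate 0%, over-reaction product 44.7% and initiator still 60.7% of its charge. The gap of 14 points between ash and maple is due to the difference in temperature programme. The forecast's 41.5% for maple is made of about 39% at the change plus about 3 points after it, whereas maple stands at 36.9% at the change and adds 1 point.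

    2 first chain carrier → ended chains (k = 6.00 × 10⁶ M⁻¹ s⁻¹, Ea = 12.0 kJ mol⁻¹)
    coupling partner + target → over-reaction product (k = 2.70 M⁻¹ min⁻¹, Ea = 45.0 kJ mol⁻¹)
    coupling partner + first chain carrier → target + second chain carrier (k = 1.86 × 10⁵ M⁻¹ min⁻¹, Ea = 25.0 kJ mol⁻¹)
    substrate + initiating radical → capped initiator + first chain carrier (k = 1.20 × 10⁵ M⁻¹ s⁻¹, Ea = 26.0 kJ mol⁻¹)
    substrate + second chain carrier → released group + first chain carrier (k = 14100 M⁻¹ s⁻¹, Ea = 24.0 kJ mol⁻¹)
    initiator → 2 initiating radical (k = 0.0250 min⁻¹, Ea = 80.0 kJ mol⁻¹)
    (constants at 25 °C)

Maple's target stands at 36.9% at the change and 37.9% at the end, beside the level 35.2%, while its substrate falls from 50.4% to 44.3% and its over-reaction product rises from 11.3% to 16.3%. Part of maple's shortfall is that loss: without the step the flask holds 55.9%. The neighbour of ash with 1.20 equiv of coupling partner has the same reckoned level 62.9%, as partner stands in both rates and cancels, and it ends at 43.6% with substrate 33% left.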